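**Retrosynthesis**
- The target's 4-methylcyclohexene is an exo Diels–Alder adduct of a 1-aryl-3-methylbutadiene with 2,4,2',4'-tetrahydroxychalcone (morachalcone A).
- The diene sits at C-5' of a (2S)-7,2',4'-trihydroxyflavanone, so the flavanone is built first and the cyclohexene is formed last.
- The flavanone comes from the oxa-Michael closure of a dienyl 2'-hydroxychalcone, which comes from Claisen–Schmidt condensation of 2,4-dihydroxyacetophenone with 5-dienyl-2,4-dihydroxybenzaldehyde.
- That aldehyde comes from Heck coupling of isoprene with 5-iodo-2,4-dihydroxybenzaldehyde, which comes from 2,4-dihydroxybenzaldehyde.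
- Ring order: pyranone (oxa-Michael), then cyclohexene (Diels–Alder).

**Assumptions**
- The Heck reaction of isoprene occurs at the vinyl CH2 to give the (E)-1-aryl-3-methylbutadiene.
- Free phenols are tolerated in every step.
- The flavanone C-2 centre does not epimerise under the mild, neutral Diels–Alder conditions.

**Route**

Step 1
Reactants: 1 (2,4-dihydroxybenzaldehyde); 2 (N-iodosuccinimide)
Product: 3 (5-iodo-2,4-dihydroxybenzaldehyde)
Conditions: NIS (1.05 equiv), MeCN, 0 °C to rt, 3 h
Reagents that add atoms: NIS, O=C1CCC(=O)N1I (delivers I)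
Why: Electrophilic aromatic iodination goes to C-5, which is para to the 2-OH, ortho to the 4-OH and meta to the CHO.

Step 2
Reactants: 3; 4 (isoprene)
Product: 5 ((E)-2,4-dihydroxy-5-(3-methylbuta-1,3-dien-1-yl)benzaldehyde)
Conditions: Pd(OAc)2 (5 mol%), P(o-tol)3 (10 mol%), Et3N, isoprene (6 equiv), MeCN, 90 °C, sealed tube, 16 h
Reagents that add atoms: isoprene, C=CC(C)=C (delivers the C5H7 dienyl unit)
Why: Mizoroki–Heck arylation occurs at the unsubstituted terminal CH2 of isoprene, and β-hydride elimination gives the E-diene.

Step 3
Reactants: 5; 6 (2,4-dihydroxyacetophenone)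
Product: 7 ((E)-1-(2,4-dihydroxyphenyl)-3-{2,4-dihydroxy-5-[(E)-3-methylbuta-1,3-dienyl]phenyl}prop-2-en-1-one)
Conditions: KOH (6 equiv), EtOH/H2O 4:1, BHT (trace), N2, rt, 48 h; then 2 M HCl to pH 2
Reagents that add atoms: none
Why: Claisen–Schmidt aldol condensation of the acetophenone enolate with the aldehyde, which is in its phenoxide form, gives the E-enone; excess base covers the four phenols.

Step 4
Reactants: 7
Product: 8 (racemic 7-hydroxy-2-{2,4-dihydroxy-5-[(E)-3-methylbuta-1,3-dienyl]phenyl}chroman-4-one)
Conditions: NaOAc (5 equiv), EtOH, reflux, N2, dark, 36 h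
Reagents that add atoms: none
Why: Intramolecular 6-endo oxa-Michael addition of the 2'-OH onto the enone; mild buffered conditions avoid acid-promoted reaction of the diene, and the new C-2 centre is racemic.

Step 5
Reactants: 8
Product: 9 ((2S)-7-hydroxy-2-{2,4-dihydroxy-5-[(E)-3-methylbuta-1,3-dienyl]phenyl}chroman-4-one)
Conditions: semi-prep chiral-phase HPLC (Chiralpak IC, n-hexane/EtOH 70:30, rt); collect the (2S) enantiomer, assigned by CD (negative n→π* band near 330 nm, as for (2S)-flavanones)
Reagents that add atoms: none
Why: Physical separation of the enantiomers sets the C-2 configuration with no chiral reagent, catalyst or auxiliary, and it is done before the Diels–Alder so only (S)-diene is carried forward.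

Step 6
Reactants: 1 (2,4-dihydroxybenzaldehyde); 6 (2,4-dihydroxyacetophenone)
Product: 10 (morachalcone A, (E)-1,3-bis(2,4-dihydroxyphenyl)prop-2-en-1-one)
Conditions: KOH (6 equiv), EtOH/H2O 4:1, N2, rt, 48 h; then 2 M HCl to pH 2
Reagents that add atoms: none
Why: The same Claisen–Schmidt condensation gives the E-chalcone dienophile.

Step 7
Reactants: 9 (diene); 10 (dienophile, 3 equiv)
Product: 11 (guangsangon N)
Conditions: PhB(OH)2 (2 equiv), 4 Å MS, MeCN, 80 °C, sealed tube, 48 h; then MeOH evaporation (×3) to remove boron; prep-HPLC to isolate the target diastereomer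
Reagents that add atoms: none (PhB(OH)2 is a removable promoter)
Why: Intermolecular [4+2] Diels–Alder, with the chalcone activated by boronate chelation at its 2'-OH and carbonyl.
- The ortho/para-matched regiochemistry puts the aroyl carbon next to the aryl-bearing diene terminus.
- E,E-geometry with exo approach gives the 1,3-cis-diaryl, trans-aroyl arrangement, which is all-equatorial and thermodynamically preferred.
- The fixed (2S) centre is the only chiral bias; it is remote, so both facial diastereomers form and the desired one is separated chromatographically.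

**Compound list**

| # | Name | SMILES | Role |
|---|---|---|---|
| 1 | 2,4-dihydroxybenzaldehyde | O=Cc1ccc(O)cc1O | starting material |
| 2 | N-iodosuccinimide | O=C1CCC(=O)N1I | starting material |
| 3 | 5-iodo-2,4-dihydroxybenzaldehyde | O=Cc1cc(I)c(O)cc1O | intermediate |
| 4 | isoprene | C=CC(C)=C | starting material |
| 5 | (E)-2,4-dihydroxy-5-(3-methylbuta-1,3-dienyl)benzaldehyde | O=Cc1cc(/C=C/C(C)=C)c(O)cc1O | intermediate |
| 6 | 2,4-dihydroxyacetophenone | CC(=O)c1ccc(O)cc1O | starting material |
| 7 | dienyl tetrahydroxychalcone | O=C(/C=C/c1cc(/C=C/C(C)=C)c(O)cc1O)c1ccc(O)cc1O | intermediate |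
| 8 | (±)-dienyl flavanone | C=C(C)/C=C/c1cc(C2CC(=O)c3ccc(O)cc3O2)c(O)cc1O | intermediate |
| 9 | (2S)-dienyl flavanone | C=C(C)/C=C/c1cc([C@@H]2CC(=O)c3ccc(O)cc3O2)c(O)cc1O | intermediate |
| 10 | morachalcone A | O=C(/C=C/c1ccc(O)cc1O)c1ccc(O)cc1O | intermediate |
| 11 | guangsangon N, (2S)-2-{5-[(1R,5S,6R)-6-(2,4-dihydroxybenzoyl)-5-(2,4-dihydroxyphenyl)-3-methylcyclohex-2-en-1-yl]-2,4-dihydroxyphenyl}-7-hydroxychroman-4-one | CC1=C[C@@H](c2cc([C@@H]3CC(=O)c4ccc(O)cc4O3)c(O)cc2O)[C@H](C(=O)c2ccc(O)cc2O)[C@@H](c2ccc(O)cc2O)C1 | target |

**Atom check:** 9 (C20H18O5) + 10 (C15H12O5) = C35H30O10, which is the formula of 11. 9 is an isomer of 7, and 7 = 5 + 6 − H2O.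

**Step count:** 7 steps in total; the longest linear sequence is 6 steps (1 → 3 → 5 → 7 → 8 → 9 → 11).

**Three steps most likely to fail**
1. **Step 7 (Diels–Alder).** Exo selectivity may be modest, the facial ratio relative to C-2 is expected to be near 1:1, and the free polyphenols or flavanone ring-opening could interfere.
   - Fallback: a different approach. Use a protected (E)-2,4-bis(MOM-oxy)cinnamoyl Weinreb amide as dienophile with diene 9 (MOM-protected). After the cycloaddition, add 2,4-bis(MOM-oxy)phenyllithium to the amide to install the aroyl group, then remove the MOM groups.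
2. **Step 2 (Heck with isoprene).** Regioselectivity, isoprene oligomerisation and free-phenol poisoning of Pd are all risks.
   - Fallback: reverse the polarity. Convert 3 to its bis-MOM aryl boronate and couple it with (E)-1-bromo-3-methylbuta-1,3-diene under Suzuki conditions, or build the diene by Wittig olefination with the methallyl ylide on a formyl precursor.
3. **Step 3 (Claisen–Schmidt with free phenols and a diene).** Yield may be low from phenoxide deactivation of the aldehyde and diene polymerisation under strong base.
   - Fallback: skip the aldol. Use Pd-catalysed 1,4-conjugate arylation of 7-hydroxychromone with the 2,4-dihydroxy-5-dienylphenylboronic ester to give racemic 8 directly, then resolve as in step 5.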